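The numbers in the tables were generated by integration on assumed constants; the scatter is artificial.

It was impossible to read the green run as the grey run on a clock sped up in proportion to the enzyme: at the same product of time and loading, green at 10.0 min held 66.6% of its starting material and grey at 40.0 min held 51.1%.

in all of them: starting material 0.20 M

| run | second substrate | enzyme | remark | time |
|---|---|---|---|---|
| grey | 1 equiv (in portions, 3) | 0.0012 mol% | run made earlier; portions every 10 s |  |
| green | 1 equiv (in portions, 3) | 0.0048 mol% | run made earlier; portions every 10 s |  |
| flask | 1.00 equiv (in portions, 3) | 0.0024 mol% | the portions of second substrate follow each other after 10 s, the first at the start | 30 min |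

| run | time / min | target / % | starting material / % |
|---|---|---|---|
| grey | 3.00 | 4.4 | 95.6 |
| grey | 5.00 | 7.6 | 93.0 |
| grey | 10.0 | 14.1 | 86.3 |
| grey | 20.0 | 27.8 | 72.6 |
| grey | 40.0 | 49.5 | 51.1 |
| green | 3.00 | 10.8 | 89.1 |
| green | 10.0 | 32.2 | 66.6 |
| green | 15.0 | 45.6 | 54.2 |
| green | 25.0 | 64.7 | 35.6 |
| green | 40.0 | 81.7 | 19.2 |

(each reading ± 0.5 percentage points)

- concentration of target at 30 min, in M
- concentration of starting material at 30 min, in M



I took two times, the half-lives of starting material read at the last point of each run: 41.3 min in grey and 16.8 min in green. Green carried 4.00 times grey's enzyme, and a proportional clock gives 10.3 min, so the green reading was longer than that. The logarithm of the ratio of the two times, 2.46, over the logarithm of the loading ratio came to 0.649: this is the apparent order in enzyme, the power of the loading that the rate follows.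

The new flask has twice grey's loading, so I reckoned a half-life of 26.3 min. That leaves 0.0908 M of starting material at 30 min and 0.109 M of target, since the last green readings sum to 101% of the charge.

The forecast also saw the rate lag behind the enzyme (“Four times the enzyme therefore gives only about 2.5 times the rate”) and gave 0.108 M of target (0.102 M to 0.113 M) and 0.093 M of starting material (0.087 M to 0.099 M), slightly more starting material than mine.

The flask gave 0.110 M of target and 0.0896 M of starting material, inside both ranges of the forecast. It was still working at 30 min, with 45% of its starting material unbound and 68.3% of its enzyme in the resting dimer, its resting state.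

    complex A → enzyme + target (k = 72.0 s⁻¹)
    complex B → enzyme + second product (k = 800 s⁻¹)
    starting material + enzyme ⇌ complex A (K = 7.40 L mol⁻¹, k = 20000 L mol⁻¹ s⁻¹)
    2 enzyme ⇌ resting dimer, settled at all times (K = 2.00 × 10⁶ L mol⁻¹)
    second substrate + enzyme ⇌ complex B (K = 2.00 L mol⁻¹, k = 3.30 × 10⁵ L mol⁻¹ s⁻¹)

The flask's own half-life, 25.9 min, puts the order at 0.674 against the 0.649 from the two earlier runs. I carried 0.649 to the neighbour flask, charged with 0.0041 mol% of enzyme and otherwise like this one. It gives a half-life of 18.6 min and 32.7% of starting material left at 30 min. That neighbour kept 32% unbound and held 67.6% of its charge as target.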